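**Retrosynthetic overview**

1. The target is a (5Z)-5-ylidene-3-(hydroxymethyl)furan-2(5H)-one with one (S)-CH(CH3) center, an (E,E)-4-methyl-diene and a 3-(furan-3-ylmethyl)furan; the last disconnection is O-desilylation.
2. Key disconnection: the CH2–CH(CH3) bond between the dienyl CH2 and the stereocenter, made by an ε-selective, enantioselective palladium-catalyzed allylic alkylation of a 5-[(E)-propenyl]-2-silyloxyfuran with a (2E,4E)-dienyl methyl carbonate.
3. Enabling feature: the CH(CH3) carbon is the ε-carbon of the array O1–C2(=O)–C3=C4–C5=CH–CH of the lactone ring. Its O-silylated, deprotonated form is an aromatic furan (O1, C2–C5) whose electron density reaches the ε-carbon, and bond formation there restores the (Z)-5-ylidene butenolide. The CH2 partner is the end of a penta-2,4-dienyl unit that gives an η3-allyl palladium cation.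
4. Dienyl carbonate: 3,4-dibromofuran → lithiation and addition to furan-3-carbaldehyde → deoxygenation → vinylation → hydroboration and B-alkyl Suzuki coupling with (2E,4E)-5-iodo-4-methylpenta-2,4-dien-1-ol (from carboalumination of pent-2-en-4-yn-1-ol) → carbonate.
5. Rings: both furans are bought; the butenolide is closed by ring-closing metathesis, extended to the 5-propylidene lactone, aromatized to the silyloxyfuran, and returned to the lactone in the key step.

Key step: step 12

Assumption: the sense of asymmetric induction in step 12 cannot be taken from a matching precedent; the ligand is defined as the enantiomer that leads to the (S)-configured product in a pilot run.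

**Route**

Step 1
Reactants: 1 3,4-dibromofuran; 2 furan-3-carbaldehyde
Product: 4 (4-bromofuran-3-yl)(furan-3-yl)methanol (racemic), via 3-bromo-4-lithiofuran 3 (not isolated)
Conditions: n-BuLi (1.0 equiv), Et2O, –78 °C; then 2, –78 °C; H2O
Reagents that add atoms: n-butyllithium, [Li]CCCC (lithium held by 3 only)
Why: Bromine–lithium exchange stops after one bromine at –78 °C, where 3-lithiofurans do not yet rearrange, and the aryllithium adds 1,2 to the aldehyde (halogen–metal exchange and carbonyl addition); the carbinol center is racemic and is erased in step 2.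

Step 2
Reactants: 4 (4-bromofuran-3-yl)(furan-3-yl)methanol
Product: 5 3-bromo-4-(furan-3-ylmethyl)furan
Conditions: Et3SiH (3 equiv), CF3CO2H (3 equiv), CH2Cl2 (dilute), –20 to 0 °C
Reagents that add atoms: none
Why: Ionic hydrogenation: the cation stabilized by both 3-furyl groups should be reduced by hydride transfer from the excess silane faster than it can alkylate a furan ring in cold, dilute solution; the C–Br bond is inert.

Step 3
Reactants: 5 3-bromo-4-(furan-3-ylmethyl)furan; 6 4,4,5,5-tetramethyl-2-vinyl-1,3,2-dioxaborolane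
Product: 7 3-ethenyl-4-(furan-3-ylmethyl)furan
Conditions: Pd(dppf)Cl2 (5 mol%), K3PO4, 1,4-dioxane/H2O, 80 °C
Reagents that add atoms: none
Why: Suzuki–Miyaura coupling of a heteroaryl bromide with an alkenylboronic ester; the C–Br bond is the only site for oxidative addition.

Step 4
Reactants: 8 (E)-pent-2-en-4-yn-1-ol
Product: 10 (2E,4E)-5-iodo-4-methylpenta-2,4-dien-1-ol, via alkenylalane 9 (not isolated)
Conditions: Me3Al (3 equiv), Cp2ZrCl2 (0.3 equiv), ClCH2CH2Cl, 0 °C to rt; then I2, THF, –30 to 0 °C; aq. K2CO3
Reagents that add atoms: trimethylaluminium, C[Al](C)C; iodine, II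
Why: Zirconium-catalyzed carboalumination (Negishi) adds methyl and aluminium syn across the terminal alkyne with aluminium on the terminal carbon, and iodine replaces aluminium with retention, so the new trisubstituted olefin should be E; the existing E olefin is a spectator.

Step 5
Reactants: 7 3-ethenyl-4-(furan-3-ylmethyl)furan; 10 (2E,4E)-5-iodo-4-methylpenta-2,4-dien-1-ol
Product: 12 (2E,4E)-7-[4-(furan-3-ylmethyl)furan-3-yl]-4-methylhepta-2,4-dien-1-ol, via alkyl-9-BBN 11 (not isolated)
Conditions: 9-BBN (1.2 equiv), THF, 0 °C to rt; then 10, Pd(dppf)Cl2 (5 mol%), AsPh3 (10 mol%), aq. Cs2CO3, DMF, rt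
Reagents that add atoms: 9-borabicyclo[3.3.1]nonane, [H]B1C2CCCC1CCC2 (boron held by 11 only)
Why: 9-BBN hydroborates the vinyl group at its terminal carbon while the furans stay inert, and the B-alkyl Suzuki–Miyaura coupling with the alkenyl iodide should proceed with retention of both olefin geometries; the free hydroxyl is tolerated.

Step 6
Reactants: 12 (2E,4E)-7-[4-(furan-3-ylmethyl)furan-3-yl]-4-methylhepta-2,4-dien-1-ol
Product: 13 (2E,4E)-7-[4-(furan-3-ylmethyl)furan-3-yl]-4-methylhepta-2,4-dien-1-yl methyl carbonate
Conditions: ClCO2Me (1.5 equiv), pyridine, CH2Cl2, 0 °C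
Reagents that add atoms: methyl chloroformate, COC(=O)Cl
Why: Acylation of a primary allylic alcohol with a chloroformate; it installs the leaving group that palladium ionizes in step 12.

Step 7
Reactants: 14 prop-2-enyl prop-2-enoate (allyl acrylate); 15 formaldehyde (37% in water)
Product: 16 prop-2-enyl 2-(hydroxymethyl)prop-2-enoate
Conditions: DABCO (0.5 equiv), 1,4-dioxane/H2O, rt
Reagents that add atoms: none
Why: Morita–Baylis–Hillman reaction: the amine adds to the acrylate, the ammonium enolate adds to formaldehyde, and the amine is eliminated.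

Step 8
Reactants: 16 prop-2-enyl 2-(hydroxymethyl)prop-2-enoate
Product: 17 prop-2-enyl 2-({[tri(propan-2-yl)silyl]oxy}methyl)prop-2-enoate
Conditions: i-Pr3SiCl (1.1 equiv), imidazole (2 equiv), DMF, rt
Reagents that add atoms: chlorotri(propan-2-yl)silane, CC(C)[Si](Cl)(C(C)C)C(C)C
Why: Silylation of a primary alcohol; the bulky silyl ether should survive all later steps and shields C3 of the lactone in the key step.

Step 9
Reactants: 17 prop-2-enyl 2-({[tri(propan-2-yl)silyl]oxy}methyl)prop-2-enoate
Product: 18 3-({[tri(propan-2-yl)silyl]oxy}methyl)furan-2(5H)-one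
Conditions: second-generation Grubbs catalyst, RuCl2(H2IMes)(PCy3)(=CHPh) (5 mol%), CH2Cl2 (0.01 M), reflux
Reagents that add atoms: none
Why: Ring-closing metathesis of an allyl acrylate to the five-membered unsaturated lactone, driven by loss of ethene; the 1,1-disubstituted acrylate olefin calls for the second-generation catalyst and dilution.

Step 10
Reactants: 18 3-({[tri(propan-2-yl)silyl]oxy}methyl)furan-2(5H)-one; 19 propanal
Product: 22 (5Z)-5-propylidene-3-({[tri(propan-2-yl)silyl]oxy}methyl)furan-2(5H)-one, via silyloxyfuran 20 (not isolated), via silyl aldol ether 21 (not isolated)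
Conditions: t-BuMe2SiOTf (1.1 equiv), i-Pr2NEt (1.3 equiv), CH2Cl2, 0 °C; then –78 °C, propanal (1.5 equiv), t-BuMe2SiOTf (0.3 equiv); then DBU (2.5 equiv), –78 °C to rt
Reagents that add atoms: tert-butyldimethylsilyl triflate, CC(C)(C)[Si](C)(C)OS(=O)(=O)C(F)(F)F (silyl group held by 20 and 21, lost again in the elimination)
Why: O-silylation with γ-deprotonation gives the 2-silyloxyfuran, which adds through C5 to the silyl-activated aldehyde (vinylogous Mukaiyama aldol reaction), and DBU then removes H5 and expels silanolate (E1cB) to the conjugated ylidene lactone, whose Z isomer should prevail because the ethyl group avoids H4; the two stereocenters of 21 are destroyed.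

Step 11
Reactants: 22 (5Z)-5-propylidene-3-({[tri(propan-2-yl)silyl]oxy}methyl)furan-2(5H)-one
Product: 23 tert-butyldimethyl({5-[(1E)-prop-1-en-1-yl]-3-({[tri(propan-2-yl)silyl]oxy}methyl)furan-2-yl}oxy)silane
Conditions: t-BuMe2SiOTf (1.1 equiv), Et3N (1.5 equiv), CH2Cl2, 0 °C; pentane extraction, used without chromatography
Reagents that add atoms: tert-butyldimethylsilyl triflate, CC(C)(C)[Si](C)(C)OS(=O)(=O)C(F)(F)F
Why: Soft enolization: silylation of the lactone carbonyl oxygen acidifies the ε-CH2, and the amine removes one of its protons to give the aromatic 2-silyloxyfuran with an (E)-propenyl group (methyl anti to the ring).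

Step 12
Reactants: 13 (2E,4E)-7-[4-(furan-3-ylmethyl)furan-3-yl]-4-methylhepta-2,4-dien-1-yl methyl carbonate; 23 tert-butyldimethyl({5-[(1E)-prop-1-en-1-yl]-3-({[tri(propan-2-yl)silyl]oxy}methyl)furan-2-yl}oxy)silane
Product: 24 (5Z)-5-{(2S,4E,6E)-9-[4-(furan-3-ylmethyl)furan-3-yl]-2,6-dimethylnona-4,6-dien-1-ylidene}-3-({[tri(propan-2-yl)silyl]oxy}methyl)furan-2(5H)-one
Conditions: Pd2(dba)3·CHCl3 (2.5 mol%), DACH-phenyl Trost ligand (7.5 mol%, enantiomer that gives the (2S) product), 23 (1.2 equiv), degassed CH2Cl2, 0 °C to rt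
Reagents that add atoms: none
Why: Proposed new method: zerovalent palladium ionizes carbonate 13 to a cationic η3-(2E,4E)-dienyl complex, CO2 and methoxide; methoxide removes the O-silyl group of 23, and the aromatic 5-(E-propenyl)furan-2-olate so freed attacks the unsubstituted CH2 terminus of the allyl ligand from outside the coordination sphere through its ε-carbon, which turns the furan back into the 5-ylidene-furan-2(5H)-one. The closest known reaction types are the Tsuji–Trost allylation of silyl enol ethers by allyl carbonates, the palladium-catalyzed asymmetric allylic alkylation of prochiral enolates and of butenolide dienolates with this ligand class, and the ε-selective (bis-vinylogous) Mukaiyama aldol addition of 5-alkenyl-2-silyloxyfurans; an ε-selective allylic alkylation of such a furanolate is not known. No ring is closed, the furan ring is only dearomatized, and the exocyclic C5=CH bond should form with Z geometry because the ε-carbon reacts from the s-trans C4=C5–CH=CH conformer, which keeps it on the side of the ring oxygen and away from H4. The (S) center at the ε-carbon is controlled by the chiral pocket of the bisphosphine ligand, which must distinguish the two faces of the flat (E)-propenyl terminus; this is the element with the least precedent. Site selectivity is needed on both partners: on the nucleophile, C3 (flanked by CH2OSi(i-Pr)3 and the ring oxygen substituent) and C5 (bearing the propenyl group) would both become quaternary, whereas the ε-carbon is secondary and gives the fully conjugated product, and O-allylation is reversible under the catalyst; on the electrophile, the CH2 terminus is the least hindered and attack there keeps the E,E-diene conjugated. Because methoxide is consumed by silicon, no base should remain that could remove the still acidic ε-hydrogen of 24 and erase the new center.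

Step 13
Reactants: 24 (5Z)-5-{(2S,4E,6E)-9-[4-(furan-3-ylmethyl)furan-3-yl]-2,6-dimethylnona-4,6-dien-1-ylidene}-3-({[tri(propan-2-yl)silyl]oxy}methyl)furan-2(5H)-one
Product: 25 (5Z)-5-{(2S,4E,6E)-9-[4-(furan-3-ylmethyl)furan-3-yl]-2,6-dimethylnona-4,6-dien-1-ylidene}-3-(hydroxymethyl)furan-2(5H)-one (target)
Conditions: HF·pyridine, pyridine, THF, 0 °C to rt
Reagents that add atoms: none
Why: Fluoride cleavage of the primary silyl ether under buffered, non-basic conditions should leave the base-sensitive ε-stereocenter, the Z-ylidene lactone, the diene and both furans untouched.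

**Compound list**

1 | 3,4-dibromofuran | Brc1cocc1Br | starting material
2 | furan-3-carbaldehyde | O=Cc1ccoc1 | starting material
3 | 3-bromo-4-lithiofuran | [Li]c1cocc1Br | intermediate
4 | (4-bromofuran-3-yl)(furan-3-yl)methanol (racemic) | OC(c1ccoc1)c1cocc1Br | intermediate
5 | 3-bromo-4-(furan-3-ylmethyl)furan | Brc1cocc1Cc1ccoc1 | intermediate
6 | 4,4,5,5-tetramethyl-2-vinyl-1,3,2-dioxaborolane | C=CB1OC(C)(C)C(C)(C)O1 | starting material
7 | 3-ethenyl-4-(furan-3-ylmethyl)furan | C=Cc1cocc1Cc1ccoc1 | intermediate
8 | (E)-pent-2-en-4-yn-1-ol | OC/C=C/C#C | starting material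
9 | dimethylaluminium (2E,4E)-5-(dimethylalumanyl)-4-methylpenta-2,4-dien-1-olate | C[Al](C)OC/C=C/C(C)=C/[Al](C)C | intermediate
10 | (2E,4E)-5-iodo-4-methylpenta-2,4-dien-1-ol | OC/C=C/C(C)=C/I | intermediate
11 | 9-{2-[4-(furan-3-ylmethyl)furan-3-yl]ethyl}-9-borabicyclo[3.3.1]nonane | C(Cc1cocc1Cc1ccoc1)B1C2CCCC1CCC2 | intermediate
12 | (2E,4E)-7-[4-(furan-3-ylmethyl)furan-3-yl]-4-methylhepta-2,4-dien-1-ol | OC/C=C/C(C)=C/CCc1cocc1Cc1ccoc1 | intermediate
13 | (2E,4E)-7-[4-(furan-3-ylmethyl)furan-3-yl]-4-methylhepta-2,4-dien-1-yl methyl carbonate | COC(=O)OC/C=C/C(C)=C/CCc1cocc1Cc1ccoc1 | intermediate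
14 | prop-2-enyl prop-2-enoate (allyl acrylate) | C=CC(=O)OCC=C | starting material
15 | formaldehyde | C=O | starting material
16 | prop-2-enyl 2-(hydroxymethyl)prop-2-enoate | C=C(CO)C(=O)OCC=C | intermediate
17 | prop-2-enyl 2-({[tri(propan-2-yl)silyl]oxy}methyl)prop-2-enoate | C=C(CO[Si](C(C)C)(C(C)C)C(C)C)C(=O)OCC=C | intermediate
18 | 3-({[tri(propan-2-yl)silyl]oxy}methyl)furan-2(5H)-one | O=C1OCC=C1CO[Si](C(C)C)(C(C)C)C(C)C | intermediate
19 | propanal | CCC=O | starting material
20 | tert-butyldimethyl{[3-({[tri(propan-2-yl)silyl]oxy}methyl)furan-2-yl]oxy}silane | CC(C)(C)[Si](C)(C)Oc1occc1CO[Si](C(C)C)(C(C)C)C(C)C | intermediate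
21 | 5-{1-[(tert-butyldimethylsilyl)oxy]propyl}-3-({[tri(propan-2-yl)silyl]oxy}methyl)furan-2(5H)-one (racemic mixture of diastereomers) | CCC(O[Si](C)(C)C(C)(C)C)C1OC(=O)C(CO[Si](C(C)C)(C(C)C)C(C)C)=C1 | intermediate
22 | (5Z)-5-propylidene-3-({[tri(propan-2-yl)silyl]oxy}methyl)furan-2(5H)-one | CC/C=C1/C=C(CO[Si](C(C)C)(C(C)C)C(C)C)C(=O)O1 | intermediate
23 | tert-butyldimethyl({5-[(1E)-prop-1-en-1-yl]-3-({[tri(propan-2-yl)silyl]oxy}methyl)furan-2-yl}oxy)silane | C/C=C/c1cc(CO[Si](C(C)C)(C(C)C)C(C)C)c(O[Si](C)(C)C(C)(C)C)o1 | intermediate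
24 | (5Z)-5-{(2S,4E,6E)-9-[4-(furan-3-ylmethyl)furan-3-yl]-2,6-dimethylnona-4,6-dien-1-ylidene}-3-({[tri(propan-2-yl)silyl]oxy}methyl)furan-2(5H)-one | CC(/C=C/C[C@H](C)/C=C1/C=C(CO[Si](C(C)C)(C(C)C)C(C)C)C(=O)O1)=C\CCc1cocc1Cc1ccoc1 | intermediate
25 | (5Z)-5-{(2S,4E,6E)-9-[4-(furan-3-ylmethyl)furan-3-yl]-2,6-dimethylnona-4,6-dien-1-ylidene}-3-(hydroxymethyl)furan-2(5H)-one | CC(/C=C/C[C@H](C)/C=C1/C=C(CO)C(=O)O1)=C\CCc1cocc1Cc1ccoc1 | target

**Step count and risks**

Total step count: 13. Longest linear sequence: 7 steps (steps 1, 2, 3, 5, 6, 12, 13, or equally steps 7 to 13).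

Steps most likely to fail:

1. Step 12 (proposed new method). What may go wrong: bond formation through C3 or C5 of the furanolate instead of the ε-carbon (C3 attack is the site favored in known palladium-catalyzed allylations of butenolide dienolates), weak facial discrimination at the remote ε-carbon, or loss of the new center by proton exchange. The fallback sets out from 12 and 18 and comes back at 24; it fixes the stereocenter by an Evans alkylation and attaches the lactone afterwards. Dienol 12 would be converted with CBr4/PPh3 (CH2Cl2, 0 °C) into 3-[(3E,5E)-7-bromo-4-methylhepta-3,5-dien-1-yl]-4-(furan-3-ylmethyl)furan F1. The sodium enolate of commercial (R)-4-benzyl-3-propanoyl-1,3-oxazolidin-2-one (NaN(SiMe3)2, THF, –78 °C) would be alkylated with F1 on the face opposite the benzyl group to give the (2S)-acyl oxazolidinone F2. LiBH4/MeOH (THF, 0 °C) would release the (2S)-2,6-dimethyl-dienol F3, and Dess–Martin periodinane (NaHCO3, CH2Cl2) would give the (2S)-aldehyde F4. Silyloxyfuran 20, generated from 18 as in step 10, would add to F4 in a vinylogous Mukaiyama aldol reaction (t-BuMe2SiOTf cat., CH2Cl2, –78 °C) to give the silyl aldol ether F5, and DBU would eliminate silanol to give 24.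

2. Step 10. What may go wrong: silyl enol ether formation and self-condensation of the enolizable aldehyde in competition with the vinylogous addition, and incomplete Z selectivity in the elimination. The fallback sets out from 18 (through 20) and comes back at 22; it makes the exocyclic olefin by a Wittig reaction instead of an aldol–elimination sequence. Silyloxyfuran 20 would be brominated at C5 with N-bromosuccinimide (THF, –78 °C) to 5-bromo-3-({[tri(propan-2-yl)silyl]oxy}methyl)furan-2(5H)-one F6. PPh3 (MeCN, rt) would convert it into the lactone phosphonium bromide F7, and the ylide formed with Et3N (CH2Cl2, 0 °C) would condense with propanal 19 to give 22; any E isomer would be equilibrated with a trace of iodine in light.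

3. Step 2. What may go wrong: acid-induced oligomerization of the furan rings by Friedel–Crafts capture of the difurylmethyl cation before hydride transfer. The fallback sets out from 4 and comes back at 5; it removes the oxygen under basic conditions instead of through a cation. Carbinol 4 would be oxidized with MnO2 (CH2Cl2, rt) to (4-bromofuran-3-yl)(furan-3-yl)methanone F8, and Wolff–Kishner reduction in the Huang-Minlon manner (N2H4·H2O, KOH, diethylene glycol, 130 then 190 °C) through the hydrazone F9 would give 5.

**Further compounds**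

F1 | step 12 | 3-[(3E,5E)-7-bromo-4-methylhepta-3,5-dien-1-yl]-4-(furan-3-ylmethyl)furan | BrC/C=C/C(C)=C/CCc1cocc1Cc1ccoc1
F2 | step 12 | (4R)-4-benzyl-3-{(2S,4E,6E)-9-[4-(furan-3-ylmethyl)furan-3-yl]-2,6-dimethylnona-4,6-dienoyl}-1,3-oxazolidin-2-one | O=C(N1[C@H](Cc2ccccc2)COC1=O)[C@@H](C)C/C=C/C(C)=C/CCc1cocc1Cc1ccoc1
F3 | step 12 | (2S,4E,6E)-9-[4-(furan-3-ylmethyl)furan-3-yl]-2,6-dimethylnona-4,6-dien-1-ol | OC[C@@H](C)C/C=C/C(C)=C/CCc1cocc1Cc1ccoc1
F4 | step 12 | (2S,4E,6E)-9-[4-(furan-3-ylmethyl)furan-3-yl]-2,6-dimethylnona-4,6-dienal | O=C[C@@H](C)C/C=C/C(C)=C/CCc1cocc1Cc1ccoc1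
F5 | step 12 | 5-{(2S,4E,6E)-1-[(tert-butyldimethylsilyl)oxy]-9-[4-(furan-3-ylmethyl)furan-3-yl]-2,6-dimethylnona-4,6-dien-1-yl}-3-({[tri(propan-2-yl)silyl]oxy}methyl)furan-2(5H)-one (mixture at the carbinol carbon and C5) | CC(C)(C)[Si](C)(C)OC([C@@H](C)C/C=C/C(C)=C/CCc1cocc1Cc1ccoc1)C1OC(=O)C(CO[Si](C(C)C)(C(C)C)C(C)C)=C1
F6 | step 10 | 5-bromo-3-({[tri(propan-2-yl)silyl]oxy}methyl)furan-2(5H)-one (racemic) | BrC1OC(=O)C(CO[Si](C(C)C)(C(C)C)C(C)C)=C1
F7 | step 10 | triphenyl[5-oxo-4-({[tri(propan-2-yl)silyl]oxy}methyl)-2,5-dihydrofuran-2-yl]phosphonium bromide | [Br-].O=C1OC([P+](c2ccccc2)(c2ccccc2)c2ccccc2)C=C1CO[Si](C(C)C)(C(C)C)C(C)C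
F8 | step 2 | (4-bromofuran-3-yl)(furan-3-yl)methanone | O=C(c1ccoc1)c1cocc1Br
F9 | step 2 | (4-bromofuran-3-yl)(furan-3-yl)methanone hydrazone | NN=C(c1ccoc1)c1cocc1Br
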